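**Strategy**

The ten-membered ring (C1–C10; C15 on C4, C11 on C7) is traced to a cyclodeca-1(10),4-diene whose unit C10=C1–C2–C3–C4=C5 is a 1,5-diene flanked by the C9 ketone and the C15 ester: the retro-[2+2] signature of a bicyclo[2.2.0]hexane. The key step is therefore the [2+2] photocycloaddition of (R)-5-silyloxy-2-methylcyclohex-2-enone, made from carvone, with methyl cyclobut-1-enecarboxylate; in one operation it forms C1–C10 and C4–C5, closes the cyclobutane and delivers the 6-4-4 tricycle that heat opens to the medium ring. A C9-tethered olefination fixes the C7=C11 geometry, and two tartrate-controlled epoxidations set all four stereocentres.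

Key step: step 6

**Remarks on the chemistry (assumptions)**

- Numbering throughout: ring C1–C10 with C1=C10 and the C9 ketone; C14 is the methyl on C10; C15 is on C4; C11 is on C7 and carries C12 (CH2O) and C13 (CH3).
- Read from the SMILES, the target is 4R,5R,7S,11R with an E C1=C10 bond. C3 and C6 are cis on the 4,5-epoxide and C12 is cis to C8 on the 7,11-epoxide. The diene must therefore be E at C1=C10 with C3/C6 cis at C4=C5, and the exocyclic olefin must carry C12 on the C8 side.
- Photoadduct 10 is drawn with the new C4–C5 bond anti to the C7 silyloxy group, the facial sense expected for a 5-substituted cyclohexenone. The syn-facial cis-anti-cis isomer would converge on the same diene 11, because C7 is the only stereocentre that survives step 7.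
- Both epoxidations need the same ligand, D-(−)-diethyl tartrate. The C9 carbinol freed in step 13 is itself allylic, so it is set 9S in step 8 (the slow-reacting sense for that tartrate) and is oxidised by an allylic-selective oxidant after the epoxidations.
- Compounds 1, 7 and 13 are taken as catalogue materials.

**Route**

Step 1
Reactants: 1 (R)-carvone
Product: 4 (1R)-4-methyl-5-oxocyclohex-3-en-1-yl acetate, via methoxy hydroperoxide 2 (not isolated), via peroxyacetate 3 (not isolated)
Conditions: O3, CH2Cl2/MeOH, −78 °C; then Ac2O, Et3N, DMAP (cat.), −78 °C to rt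
Reagents that add atoms: ozone O=[O+][O-]; methanol CO; acetic anhydride CC(=O)OC(C)=O
Why: Ozonolysis in methanol cleaves only the electron-rich isopropenyl group, and Criegee rearrangement of the acetylated α-methoxy hydroperoxide moves the ring carbon to oxygen with retention, so the C7 oxygen takes the place and configuration of the isopropenyl carbon.

Step 2
Reactants: 4 (1R)-4-methyl-5-oxocyclohex-3-en-1-yl acetate
Product: 5 (5R)-5-hydroxy-2-methylcyclohex-2-en-1-one
Conditions: K2CO3 (cat.), MeOH, 0 °C
Reagents that add atoms: none
Why: Base-catalysed transesterification in cold methanol frees the alcohol faster than the β-oxygenated enone can eliminate to the cresol, and the stereocentre is not touched.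

Step 3
Reactants: 5 (5R)-5-hydroxy-2-methylcyclohex-2-en-1-one
Product: 6 (5R)-5-[(tert-butyldimethylsilyl)oxy]-2-methylcyclohex-2-en-1-one
Conditions: TBSCl, imidazole, DMF, 0 °C to rt
Reagents that add atoms: tert-butyldimethylsilyl chloride CC(C)(C)[Si](C)(C)Cl
Why: Standard imidazole-mediated silylation of a secondary alcohol gives an ether that is transparent above 300 nm and stable to neutral thermolysis.

Step 4
Reactants: 7 ethyl 1-bromocyclobutane-1-carboxylate
Product: 8 cyclobut-1-ene-1-carboxylic acid
Conditions: KOH, PhMe, reflux; then aq. HCl, 0 °C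
Reagents that add atoms: potassium hydroxide [K+].[OH-]
Why: E2 dehydrobromination of the tertiary α-bromo ester by hot KOH, with concurrent saponification, is the usual entry to this strained acrylic acid.

Step 5
Reactants: 8 cyclobut-1-ene-1-carboxylic acid
Product: 9 methyl cyclobut-1-ene-1-carboxylate
Conditions: TMSCHN2, Et2O/MeOH, 0 °C; used at once as a cold solution
Reagents that add atoms: (trimethylsilyl)diazomethane C[Si](C)(C)C=[N+]=[N-]
Why: Diazoalkane esterification is neutral and fast at 0 °C, which avoids the base- and heat-induced polymerisation of the strained acrylate.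

Step 6
Reactants: 6 (5R)-5-[(tert-butyldimethylsilyl)oxy]-2-methylcyclohex-2-en-1-one; 9 methyl cyclobut-1-ene-1-carboxylate
Product: 10 methyl 9-[(tert-butyldimethylsilyl)oxy]-6-methyl-7-oxotricyclo[4.4.0.0(2,5)]decane-2-carboxylate (cis-anti-cis; bonds C1–C10 and C4–C5 new; C4 anti to the 7R silyloxy group)
Conditions: hν (350 nm, Pyrex), 9 (4 equiv), CH2Cl2 (degassed), −40 °C
Reagents that add atoms: none
Why: Excitation of the enone and intersystem crossing give the twisted triplet, which adds to the strained, unhindered cyclobutene C=C to form a triplet 1,4-diradical that closes after spin inversion; this is the intermolecular enone–alkene [2+2] photocycloaddition in the form practised with cyclobutenecarboxylates. The one new ring, the cyclobutane C5–C10–C1–C4, closes by radical recombination within that diradical (1,4-closure), the cyclohexanone and cyclobutene rings being carried in unchanged. C5 and C10 end cis because the six-membered ring relaxes to the cis 6-4 fusion before closure, C1 and C4 are cis by the constraint of the cyclobutene ring, and the two outer rings lie anti across the new cyclobutane for steric reasons (cis-anti-cis). The enone face is chosen by the C7 silyloxy group: bonding at C5 should occur axially on the half-chair, anti to the pseudo-equatorial OSi group. The step needs head-to-tail regiochemistry (C4 to C5, C1 to C10), which the C10 methyl should secure, since the alternative diradical would have to join the quaternary centres C10 and C4 and is expected to revert instead. Low temperature and an excess of the volatile cyclobutene ester are used to suppress enone dimerisation.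

Step 7
Reactants: 10 cis-anti-cis tricyclic keto ester
Product: 11 methyl (1E,4R,7E)-4-[(tert-butyldimethylsilyl)oxy]-7-methyl-6-oxocyclodeca-1,7-diene-1-carboxylate (ring numbering of this guide: E C1=C10; C3/C6 cis at C4=C5; 7R)
Conditions: PhMe (0.01 M, degassed), sealed tube, 180 °C
Reagents that add atoms: none
Why: Thermal retro-[2+2] of the bicyclo[2.2.0]hexane proceeds by homolysis of the central C1–C4 bond to a chair-like cyclohexane-1,4-diyl that cleaves C5–C10; allylic strain against the ester on the planar C4 centre should keep C6 axial at C5 and the cis ring fusion then places C9 equatorial at C10, so C4=C5 should emerge with C3/C6 cis and C1=C10 as the E-enone, whose conjugation would be lost in a Cope return to the divinylcyclohexanone.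

Step 8
Reactants: 11 (7R)-cyclodecadienone ester
Product: 12 methyl (1E,4R,6S,7E)-4-[(tert-butyldimethylsilyl)oxy]-6-hydroxy-7-methylcyclodeca-1,7-diene-1-carboxylate (the 7R,9S allylic alcohol)
Conditions: (R)-2-methyl-CBS-oxazaborolidine (0.5 equiv), catecholborane, PhMe, −78 °C
Reagents that add atoms: none
Why: Corey–Bakshi–Shibata reduction, with the α-methylalkenyl carbon C10 as the large group, should deliver hydride 1,2 under reagent control to give the 9S carbinol without touching the enoate, and this configuration later makes the ring alcohol the slow partner for D-(−)-tartrate.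

Step 9
Reactants: 12 (7R,9S)-allylic alcohol; 13 2-(diethoxyphosphoryl)propanoic acid
Product: 14 C9 2-(diethoxyphosphoryl)propanoate of 12 (both epimers at the phosphonate α-carbon)
Conditions: DCC, DMAP (cat.), CH2Cl2, 0 °C to rt
Reagents that add atoms: none
Why: Steglich esterification acylates the hindered secondary allylic alcohol with retention at C9, and the stereorandom phosphonate carbon is erased in step 12.

Step 10
Reactants: 14 C9 phosphonopropanoate silyl ether
Product: 15 (7R,9S)-C7 alcohol bearing the C9 phosphonopropanoate
Conditions: HF·pyridine, pyridine, THF, 0 °C to rt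
Reagents that add atoms: none
Why: Buffered fluoride cleavage of the silyl ether leaves both carboxylic esters and the phosphonate intact and, being non-basic, avoids a 1,3-acyl shift from O9 to O7.

Step 11
Reactants: 15 C7 alcohol
Product: 16 (9S)-C7 ketone (β-acyloxy ketone) bearing the C9 phosphonopropanoate
Conditions: Dess–Martin periodinane, CH2Cl2, 0 °C to rt
Reagents that add atoms: none
Why: Dess–Martin oxidation converts the secondary alcohol into the ketone under neutral conditions, so the β-acyloxy ketone is formed without elimination and the C7 stereocentre is removed by design.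

Step 12
Reactants: 16 C7 ketone with C9 phosphonopropanoate
Product: 17 bridged α-methyl-α,β-unsaturated δ-lactone (O9–C12(=O)–C11(CH3)=C7; 9S; C15 methyl ester retained)
Conditions: LiCl, DBU, MeCN, 0 °C to rt
Reagents that add atoms: none
Why: Intramolecular Horner–Wadsworth–Emmons olefination under Masamune–Roush conditions closes the six-membered lactone from O9, which forces C12 cis to C8 on the new tetrasubstituted C7=C11 bond, and the mild LiCl/amidine base is chosen so that ring closure outruns E1cB loss of the C9 carboxylate.

Step 13
Reactants: 17 unsaturated lactone ester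
Product: 18 (9S)-triol (C15–OH, C12–OH, C9–OH; C12 cis to C8 on C7=C11; C3/C6 cis on C4=C5; E C1=C10)
Conditions: iBu2AlH (7 equiv), CH2Cl2, −78 to 0 °C; aq. KNaC4H4O6 work-up
Reagents that add atoms: none
Why: Hydride reduction with iBu2AlH takes the conjugated methyl ester and the unsaturated lactone (through its lactol) 1,2 to the allylic alcohols, releasing O9 as the free carbinol without changing any olefin geometry.

Step 14
Reactants: 18 (9S)-triol
Product: 20 bis-epoxy triol (4,5- and 7,11-epoxides configured as in the target; 9S carbinol), via 4,5-monoepoxide 19 (not isolated)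
Conditions: Ti(OiPr)4 (1.2 equiv), D-(−)-diethyl tartrate (1.4 equiv), tBuOOH (2.2 equiv), 4 Å molecular sieves, CH2Cl2, −20 °C
Reagents that add atoms: tert-butyl hydroperoxide CC(C)(C)OO
Why: Katsuki–Sharpless asymmetric epoxidation of the two primary allylic alcohols with D-(−)-tartrate should deliver oxygen to the face that makes the carbinol-bearing carbons C4 and C11 both R, the fixed olefin geometries then giving 5R and 7R, while the 9S ring carbinol is the slow-reacting sense for this tartrate so that C1=C10 is spared.

Step 15
Reactants: 20 bis-epoxy triol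
Product: 21 (4R,5R,7S,11R)-bis-epoxy diol E-enone
Conditions: MnO2 (activated, excess), CH2Cl2, rt
Reagents that add atoms: none
Why: MnO2 oxidises only allylic alcohols, and after step 14 the C9 carbinol is the sole allylic hydroxyl, so the enone is unveiled without protecting the two primary epoxy alcohols.

Step 16
Reactants: 21 bis-epoxy diol enone
Product: 22 CNP0185847.3 (the 12,15-diacetate; 4R,5R,7S,11R; E C1=C10)
Conditions: Ac2O, pyridine, DMAP (cat.), CH2Cl2, 0 °C, directly after step 15
Reagents that add atoms: acetic anhydride CC(=O)OC(C)=O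
Why: DMAP-catalysed acetylation of the two primary alcohols needs only a mild amine base, which the enone, both epoxides and the β,γ-epoxy ketone should tolerate.

**Compound list**

1 | (R)-carvone | CC1=CC[C@H](CC1=O)C(C)=C | starting material
2 | (5R)-5-(1-hydroperoxy-1-methoxyethyl)-2-methylcyclohex-2-en-1-one (epimers at the peroxy carbon) | CC1=CC[C@H](CC1=O)C(C)(OC)OO | intermediate
3 | 1-methoxy-1-[(1R)-4-methyl-5-oxocyclohex-3-en-1-yl]ethyl peroxyacetate | CC1=CC[C@H](CC1=O)C(C)(OC)OOC(C)=O | intermediate
4 | (1R)-4-methyl-5-oxocyclohex-3-en-1-yl acetate | CC1=CC[C@H](CC1=O)OC(C)=O | intermediate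
5 | (5R)-5-hydroxy-2-methylcyclohex-2-en-1-one | CC1=CC[C@H](CC1=O)O | intermediate
6 | (5R)-5-[(tert-butyldimethylsilyl)oxy]-2-methylcyclohex-2-en-1-one | CC1=CC[C@@H](O[Si](C)(C)C(C)(C)C)CC1=O | intermediate
7 | ethyl 1-bromocyclobutane-1-carboxylate | CCOC(=O)C1(Br)CCC1 | starting material
8 | cyclobut-1-ene-1-carboxylic acid | OC(=O)C1=CCC1 | intermediate
9 | methyl cyclobut-1-ene-1-carboxylate | COC(=O)C1=CCC1 | intermediate
10 | cis-anti-cis 6-4-4 tricyclic keto ester (C4 anti to the 7R silyloxy group) | O=C1C[C@H](O[Si](C)(C)C(C)(C)C)C[C@@H]2[C@@]1(C)[C@H]1CC[C@@]21C(=O)OC | intermediate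
11 | methyl (1E,4R,7E)-4-[(tert-butyldimethylsilyl)oxy]-7-methyl-6-oxocyclodeca-1,7-diene-1-carboxylate | COC(=O)/C1=C/C[C@@H](O[Si](C)(C)C(C)(C)C)CC(=O)/C(C)=C/CC1 | intermediate
12 | methyl (1E,4R,6S,7E)-4-[(tert-butyldimethylsilyl)oxy]-6-hydroxy-7-methylcyclodeca-1,7-diene-1-carboxylate | COC(=O)/C1=C/C[C@@H](O[Si](C)(C)C(C)(C)C)C[C@H](O)/C(C)=C/CC1 | intermediate
13 | 2-(diethoxyphosphoryl)propanoic acid | CCOP(=O)(OCC)C(C)C(O)=O | starting material
14 | C9 2-(diethoxyphosphoryl)propanoate of 12 | COC(=O)/C1=C/C[C@@H](O[Si](C)(C)C(C)(C)C)C[C@H](OC(=O)C(C)P(=O)(OCC)OCC)/C(C)=C/CC1 | intermediate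
15 | (7R,9S)-C7 alcohol with C9 phosphonopropanoate | COC(=O)/C1=C/C[C@@H](O)C[C@H](OC(=O)C(C)P(=O)(OCC)OCC)/C(C)=C/CC1 | intermediate
16 | (9S)-C7 ketone with C9 phosphonopropanoate | COC(=O)/C1=C/CC(=O)C[C@H](OC(=O)C(C)P(=O)(OCC)OCC)/C(C)=C/CC1 | intermediate
17 | (9S)-bridged unsaturated δ-lactone methyl ester | COC(=O)/C1=C/CC2=C(C)C(=O)O[C@@H](C2)/C(C)=C/CC1 | intermediate
18 | (9S)-triol | OC/C1=C/C/C(=C(\C)CO)C[C@H](O)/C(C)=C/CC1 | intermediate
19 | (4R,5R,9S)-4,5-monoepoxy triol | OC[C@]12CC/C=C(\C)[C@@H](O)C/C(=C(/C)CO)C[C@H]1O2 | intermediate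
20 | bis-epoxy triol (epoxides as in the target, 9S) | OC[C@]12CC/C=C(\C)[C@@H](O)C[C@]3(C[C@H]1O2)O[C@]3(C)CO | intermediate
21 | (4R,5R,7S,11R)-bis-epoxy diol enone | OC[C@]12CC/C=C(\C)C(=O)C[C@]3(C[C@H]1O2)O[C@]3(C)CO | intermediate
22 | CNP0185847.3 | CC(=O)OC[C@]12CC/C=C(\C)C(=O)C[C@]3(C[C@H]1O2)O[C@]3(C)COC(C)=O | target

**Step count**

Total: 16 steps. Longest linear sequence: 14 steps (steps 1–3 and 6–16, from (R)-carvone); the cyclobutene branch adds steps 4 and 5.

**The three steps most likely to fail**

Step 6 (photocycloaddition). The 1,4-diradical may close in the head-to-head sense (ester carbon on C10), which acceptor alkenes often prefer, and the strained ester may photopolymerise. The fallback changes the electronic character of the alkene and sets out from 9 and 6. Ester 9 is reduced with iBu2AlH (CH2Cl2, −78 °C) to cyclobut-1-en-1-ylmethanol F1. Irradiation of F1 with 6 under the conditions of step 6 should give the hydroxymethyl tricycle F2, because alkyl-substituted alkenes place their substituted carbon on the enone β-carbon C5. Oxidation of the primary alcohol with TEMPO (cat.), NaOCl (cat.) and NaClO2 in buffered MeCN gives the tricyclic acid F3, and methylation with TMSCHN2 returns to the route at 10.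

Step 7 (thermolysis). The 1,4-diyl may fragment through the other chair, which would give the Z-enone with C3/C6 trans, and the diene may drift by Cope rearrangement on prolonged heating; the geometry is to be checked by NOE before going on. The fallback adds a second conformational bias by inverting C7 and sets out from 10. With the silyloxy group cis to C4 on the cyclohexanone ring, the unwanted chair would carry a 1,3-diaxial C4/OSi contact. Desilylation (Bu4NF, AcOH, THF) gives the tricyclic alcohol F4. Mitsunobu reaction (4-nitrobenzoic acid, PPh3, DIAD) gives the inverted 4-nitrobenzoate F5, methanolysis (K2CO3, MeOH, 0 °C) gives the 7S alcohol F6, and silylation gives the 7S silyl ether F7. Thermolysis as in step 7 should give the 7S diene F8, the enantiomer of 11. Steps 8, 9 and 10 applied to F8 give the 7S,9S alcohol F9, its phosphonopropanoate F10 and the 7S C7 alcohol F11. Oxidation as in step 11 removes C7 as a stereocentre and returns to the route at 16.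

Step 12 (olefination). The base may expel the C9 carboxylate from the β-acyloxy ketone (E1cB) or move the C4=C5 bond through the doubly activated C6 position before the hindered phosphonate closes. The fallback replaces the basic olefination by a reductive aldol and sets out from 12. Acylation with 2-bromopropanoyl bromide and pyridine gives the C9 2-bromopropanoate F12, HF·pyridine gives the C7 alcohol F13, and Dess–Martin oxidation gives the keto bromo ester F14. SmI2 (THF, −78 °C) then effects an intramolecular Reformatsky reaction, which needs no base, to give the β-hydroxy δ-lactone F15 with the same enforced C12–C8 relationship. Dehydration (SOCl2, pyridine, then DBU to bring any β,γ-isomer into conjugation) returns to the route at 17.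

**Further compounds**

F1 | step 6 | cyclobut-1-en-1-ylmethanol | OCC1=CCC1
F2 | step 6 | cis-anti-cis hydroxymethyl tricycle (C15 alcohol analogue of 10) | O=C1C[C@H](O[Si](C)(C)C(C)(C)C)C[C@@H]2[C@@]1(C)[C@H]1CC[C@@]21CO
F3 | step 6 | cis-anti-cis tricyclic carboxylic acid | O=C1C[C@H](O[Si](C)(C)C(C)(C)C)C[C@@H]2[C@@]1(C)[C@H]1CC[C@@]21C(O)=O
F4 | step 7 | (7R)-tricyclic alcohol from 10 | O=C1C[C@H](O)C[C@@H]2[C@@]1(C)[C@H]1CC[C@@]21C(=O)OC
F5 | step 7 | (7S)-tricyclic 4-nitrobenzoate | O=C1C[C@@H](OC(=O)c3ccc(cc3)[N+](=O)[O-])C[C@@H]2[C@@]1(C)[C@H]1CC[C@@]21C(=O)OC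
F6 | step 7 | (7S)-tricyclic alcohol | O=C1C[C@@H](O)C[C@@H]2[C@@]1(C)[C@H]1CC[C@@]21C(=O)OC
F7 | step 7 | (7S)-tricyclic silyl ether (C4 syn to the silyloxy group) | O=C1C[C@@H](O[Si](C)(C)C(C)(C)C)C[C@@H]2[C@@]1(C)[C@H]1CC[C@@]21C(=O)OC
F8 | step 7 | (7S)-cyclodecadienone ester (enantiomer of 11) | COC(=O)/C1=C/C[C@H](O[Si](C)(C)C(C)(C)C)CC(=O)/C(C)=C/CC1
F9 | step 7 | (7S,9S)-allylic alcohol | COC(=O)/C1=C/C[C@H](O[Si](C)(C)C(C)(C)C)C[C@H](O)/C(C)=C/CC1
F10 | step 7 | (7S,9S)-C9 phosphonopropanoate silyl ether | COC(=O)/C1=C/C[C@H](O[Si](C)(C)C(C)(C)C)C[C@H](OC(=O)C(C)P(=O)(OCC)OCC)/C(C)=C/CC1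
F11 | step 7 | (7S,9S)-C7 alcohol with C9 phosphonopropanoate | COC(=O)/C1=C/C[C@H](O)C[C@H](OC(=O)C(C)P(=O)(OCC)OCC)/C(C)=C/CC1
F12 | step 12 | C9 2-bromopropanoate of 12 | COC(=O)/C1=C/C[C@@H](O[Si](C)(C)C(C)(C)C)C[C@H](OC(=O)C(C)Br)/C(C)=C/CC1
F13 | step 12 | (7R,9S)-C7 alcohol with C9 2-bromopropanoate | COC(=O)/C1=C/C[C@@H](O)C[C@H](OC(=O)C(C)Br)/C(C)=C/CC1
F14 | step 12 | (9S)-C7 ketone with C9 2-bromopropanoate | COC(=O)/C1=C/CC(=O)C[C@H](OC(=O)C(C)Br)/C(C)=C/CC1
F15 | step 12 | (9S)-β-hydroxy δ-lactone (C7 and C11 epimers, both erased on dehydration) | COC(=O)/C1=C/CC2(O)C(C)C(=O)O[C@@H](C2)/C(C)=C/CC1
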